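1. Late in cedar, from 6.00 h to 20.0 h, Z averages 4.30% of the D charged and L 0.100%. Neither climbs beyond the scatter of 0.5 percentage points, so cedar holds Z and L at about those levels, and the rest of its D stands elsewhere, unread.

| setting | cedar | birch | green | blue | violet | amber |
|---|---|---|---|---|---|---|
| D | 0.050 M | 0.050 M | 0.050 M (fed, over 1.0 h) | 0.050 M | 0.050 M (fed, over 4.0 h) | 0.050 M (fed, over 4.0 h) |
| E | 1 equiv | 0.50 equiv | 1.00 equiv | 1.00 equiv | 1.00 equiv | 1.00 equiv |
| temperature | 100 °C | 100 °C | 100 °C | 100 °C | 100 °C |  |
| remark | run made earlier | run made earlier | all else is in the flask from the start; the feed brings no volume worth counting | everything together at the start | all else is in the flask from the start; the feed brings no volume worth counting | the addition at 60 °C, then warmed to 100 °C; the feed brings no volume worth counting |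
| time |  |  | 20 h | 20 h | 20 h | 20 h |

cedar run (percent of the D charged)

| time / h | Z / % | L / % |
|---|---|---|
| 1.50 | 0.6 | 0 |
| 3.00 | 1.8 | 0.3 |
| 6.00 | 4.2 | 0.2 |
| 10.0 | 4.5 | 0 |
| 20.0 | 4.2 | 0.1 |

birch run (percent of the D charged)

| time / min | Z / % | L / % |
|---|---|---|
| 10.0 | 1.5 | 0 |
| 30.0 | 0.7 | 0.7 |
| 60.0 | 0 | 0 |
| 80.0 | 0.2 | 0 |
| 120 | 0 | 0 |

(standard deviation of a reading: 0.5 percentage points)

* which flask leads in share of Z in Z plus L ("all alike" within 1.5 percentage points) (green / blue / violet / amber / all alike)
* share of Z in Z plus L at the end, green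
* share of Z in Z plus L at the end, blue
* share of Z in Z plus L at the end, violet
* share of Z in Z plus L at the end, amber

- steps under discussion: Z <-> L; E + Q -> J + X; E + G -> Z + X; E + J -> G + X; D + E -> Q + X
- the earlier runs do not show what temperature does; that part of a forecast is a guess

2. I freeze the pair. Once Z and L hold still, I treat [L]/[Z] as the constant of Z <-> L (thermodynamic control). I expect the feed to change how much Z forms, but not how it splits.

3. L lies inside its scatter, so the central share of 97.7% is weak. With L at its mean plus 3 standard errors of 3 readings, 0.966%, I get the floor, my cautious estimate from the readings and not a strict bound, of the end share [Z]/([Z]+[L]): 81.7%.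

4. Leave the feeds as written. Violet and amber finish feeding at 4.0 h, which leaves 16.0 h, longer than the 14.0 h over which cedar's readings stood flat, and green has longer still. Cedar and birch show nothing of temperature, so what amber's 60 °C stage does is a guess. I commit to equal shares at or above the floor.

5. The forecast says all alike, with 98%, 98%, 98% and 98% for green, blue, violet and amber (“so I expect about 98% Z in each”), and its low ends, 89% at the lowest, stand above my floor.

6. The flasks give all alike: green 83.3%, blue 83.3%, violet 83.3%, amber 83.3%, level with each other and above the floor.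

    Z ⇌ L (K = 0.200, k = 0.00230 /min, Ea = 117 kJ/mol, ΔH = −11.0 kJ/mol)
    E + Q → J + X (k = 0.100 /M/min, Ea = 89.0 kJ/mol)
    E + G → Z + X (k = 0.700 /M/min, Ea = 73.0 kJ/mol)
    E + J → G + X (k = 0.460 /M/min, Ea = 78.0 kJ/mol)
    D + E → Q + X (k = 0.240 /M/min, Ea = 77.0 kJ/mol)
    (constants at 100 °C)

In blue the forward half-life of Z to L is 5.0 h, short against the 20 h of the run. Violet left for 200 h still shows 83.3%, above the floor of 81.7%. A further flask like violet but with 0.20 M of D, at the same equivalents, holds Z 11.0% and L 2.21% at 20.0 h, so it too clears the floor, with a share of 83.3%.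

Readings and results stem from a simulated flask on assumed constants.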